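**Retrosynthetic overview**
1. Feature: ring B (primed half) differs from ring A only by the oxygens at C6' and C8', each ortho to a phenolic oxygen (C5'–O/C7'–O and C7'–O/O1'). Ring B is therefore carried as a 5',7'-dioxygenated ring, and the C6'–O and C8'–O bonds are made last by twofold Dakin oxidation of the 6',8'-dialdehyde.
2. The dialdehyde comes from Rieche diformylation of the 3,4-cis/3',4'-cis dimer in which only ring B has free phenols (ring A and both 4-aryl oxygens as benzyl carbonates).
3. C3–C3' is made by oxidative cross-coupling of the enolates of two 4-aryl-dihydrocoumarins of opposite configuration; C3 and C3' are then set by kinetic protonation of the dienolate.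
4. C4 (S) and C4' (R) are set separately by rhodium-catalysed asymmetric 1,4-arylation of two protected 5,7-dihydroxycoumarins with enantiomeric ligands.
5. No ring is closed in the route: both pyranone rings come from 5,7-dihydroxycoumarin and all benzene rings from commercial materials.

Key step: step 11

Remark on stereochemistry: chroman locants are used, unprimed for the ring A half and primed for the ring B half. The target is (3R,4S,3'S,4'R): both lactones are 3,4-cis and the two halves have opposite configuration.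

Remark on protecting groups: aryl alkyl ethers on ring A would leave C6 and C8 about as reactive toward Cl2CHOMe/TiCl4 as ring B. Ring A and both 4-aryl oxygens are therefore carried as benzyl ethers through the base-mediated steps and exchanged for electron-withdrawing, hydrogenolysable benzyl carbonates before ring B (methoxymethyl ethers) is unmasked. The final deprotection is then a neutral hydrogenolysis. 5,7-Dihydroxycoumarin and 4-(benzyloxy)phenylboronic acid are taken as commercial.

**Route**

Step 1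
Reactants: 1 5,7-dihydroxycoumarin
Product: 2 5,7-bis(benzyloxy)coumarin
Conditions: BnBr, K2CO3, DMF, 60 °C
Reagents that add atoms: benzyl bromide, BrCc1ccccc1
Why: Williamson etherification of both phenoxides, the coumarin lactone being inert to carbonate in an aprotic solvent.

Step 2
Reactants: 2 5,7-bis(benzyloxy)coumarin; 3 4-(benzyloxy)phenylboronic acid (3 equiv)
Product: 4 (4S)-5,7-bis(benzyloxy)-4-[4-(benzyloxy)phenyl]chroman-2-one
Conditions: Rh(acac)(C2H4)2 (3 mol%), (S)-SEGPHOS, 1,4-dioxane–H2O (10:1), 60 °C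
Reagents that add atoms: none
Why: Hayashi–Miyaura asymmetric 1,4-addition, in which the aryl–rhodium bisphosphine complex inserts the coumarin C3=C4 bond on one face and water protonates the rhodium enolate; the (S)-ligand is chosen because, by analogy with unsubstituted coumarins, it should set C4 as S.

Step 3
Reactants: 1 5,7-dihydroxycoumarin
Product: 5 5,7-bis(methoxymethoxy)coumarin
Conditions: MOMCl, i-Pr2NEt, CH2Cl2, 0 °C → rt
Reagents that add atoms: chloromethyl methyl ether, COCCl
Why: O-alkylation of both phenols by the reactive α-chloro ether gives the two aryl methoxymethyl acetals.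

Step 4
Reactants: 5 5,7-bis(methoxymethoxy)coumarin; 3 4-(benzyloxy)phenylboronic acid (3 equiv)
Product: 6 (4R)-4-[4-(benzyloxy)phenyl]-5,7-bis(methoxymethoxy)chroman-2-one
Conditions: Rh(acac)(C2H4)2 (3 mol%), (R)-SEGPHOS, 1,4-dioxane–H2O (10:1), 60 °C
Reagents that add atoms: none
Why: the same Hayashi–Miyaura 1,4-addition with the enantiomeric ligand should deliver the aryl group to the opposite face and set the future C4' as R.

Step 5
Reactants: 4 (4S)-5,7-bis(benzyloxy)-4-[4-(benzyloxy)phenyl]chroman-2-one (3 equiv); 6 (4R)-4-[4-(benzyloxy)phenyl]-5,7-bis(methoxymethoxy)chroman-2-one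
Product: 9 (3S,4S,3'R,4'R)-5,7-bis(benzyloxy)-4,4'-bis[4-(benzyloxy)phenyl]-5',7'-bis(methoxymethoxy)-[3,3'-bichromane]-2,2'-dione (3,4-trans/3',4'-trans), via ring A lithium enolate 7 (not isolated), via ring B lithium enolate 8 (not isolated)
Conditions: LiN(SiMe3)2, THF, −78 °C; then Cu(O2CCH(Et)Bu)2 (copper bis(2-ethylhexanoate)), −78 → 0 °C
Reagents that add atoms: none
Why: copper-mediated oxidative coupling of ester enolates joins C3 to C3' by one-electron oxidation with divalent copper, each carbon reacting on the face away from its pseudo-axial C4 aryl group so that the trans/trans isomer should prevail (C3/C3' are reset in step 6), while the threefold excess of 4 should channel most of 6 into the cross-product, which is separable from the two homodimers by its different ether pattern.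

Step 6
Reactants: 9 the 3,4-trans/3',4'-trans dimer
Product: 11 (3R,4S,3'S,4'R)-5,7-bis(benzyloxy)-4,4'-bis[4-(benzyloxy)phenyl]-5',7'-bis(methoxymethoxy)-[3,3'-bichromane]-2,2'-dione (3,4-cis/3',4'-cis), via dilithium dienolate 10 (not isolated)
Conditions: LiN(i-Pr)2 (3 equiv), THF, −78 → −40 °C; then cannulation into AcOH–THF, −78 °C
Reagents that add atoms: none
Why: twofold deprotonation gives the succinate-type dienolate in which C3 and C3' are trigonal, and irreversible kinetic protonation by inverse addition to excess acid should deliver each proton to the face opposite the pseudo-axial aryl group on the neighbouring C4 or C4', so that each new C–H is trans to that aryl group and both lactones become 3,4-cis whatever the C3/C3' configuration of 9.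

Step 7
Reactants: 11 the cis/cis tetrabenzyl ether
Product: 12 (3R,4S,3'S,4'R)-5,7-dihydroxy-4,4'-bis(4-hydroxyphenyl)-5',7'-bis(methoxymethoxy)-[3,3'-bichromane]-2,2'-dione
Conditions: H2 (1 atm), Pd/C, EtOAc–THF, rt
Reagents that add atoms: none
Why: palladium-catalysed hydrogenolysis cleaves the four benzyl ethers under neutral conditions that leave the methoxymethyl acetals, the aryl lactones and the epimerisable C3/C3' centres untouched.

Step 8
Reactants: 12 the tetraphenol
Product: 13 (3R,4S,3'S,4'R)-5,7-bis(benzyloxycarbonyloxy)-4,4'-bis[4-(benzyloxycarbonyloxy)phenyl]-5',7'-bis(methoxymethoxy)-[3,3'-bichromane]-2,2'-dione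
Conditions: CbzCl, pyridine, CH2Cl2, 0 °C
Reagents that add atoms: benzyl chloroformate, O=C(Cl)OCc1ccccc1
Why: acylation of the four phenols by the chloroformate with pyridine, a base too weak to enolise the lactones, turns ring A and both 4-aryl rings into electron-poor aryl carbonates.

Step 9
Reactants: 13 the tetracarbonate
Product: 14 (3R,4S,3'S,4'R)-5,7-bis(benzyloxycarbonyloxy)-4,4'-bis[4-(benzyloxycarbonyloxy)phenyl]-5',7'-dihydroxy-[3,3'-bichromane]-2,2'-dione
Conditions: ZnBr2, n-PrSH, CH2Cl2, 0 °C → rt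
Reagents that add atoms: none
Why: ZnBr2-activated cleavage of the two aryl methoxymethyl acetals with capture of the methoxymethyl cation by the thiol, which prevents Friedel–Crafts alkylation of the freed ring B and spares carbonates and lactones.

Step 10
Reactants: 14 the ring B diol
Product: 16 (3R,4S,3'S,4'R)-5,7-bis(benzyloxycarbonyloxy)-4,4'-bis[4-(benzyloxycarbonyloxy)phenyl]-5',7'-dihydroxy-2,2'-dioxo-[3,3'-bichromane]-6',8'-dicarbaldehyde, via bis[chloro(methoxy)methyl] adduct 15 (not isolated)
Conditions: Cl2CHOMe (4 equiv), TiCl4 (10 equiv), CH2Cl2, −20 → 0 °C; then 1 M HCl, 0 °C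
Reagents that add atoms: dichloromethyl methyl ether, COC(Cl)Cl; water, O
Why: Rieche formylation, in which the titanium phenoxides formed at O5' and O7' direct the electrophile to the ortho positions C6' and C8' (as in the known twofold formylation of acylphloroglucinols), while ring A and the 4-aryl rings are deactivated as carbonates and the base-free medium should not epimerise C3 or C3'; aqueous acid then hydrolyses the α-chloro ethers to the aldehydes.

Step 11
Reactants: 16 the 6',8'-dialdehyde
Product: 18 (3R,4S,3'S,4'R)-5,7-bis(benzyloxycarbonyloxy)-4,4'-bis[4-(benzyloxycarbonyloxy)phenyl]-5',6',7',8'-tetrahydroxy-[3,3'-bichromane]-2,2'-dione, via bis-formate 17 (not isolated)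
Conditions: mCPBA (2.4 equiv), CH2Cl2, 0 °C → rt; Me2S; then 1 M HCl, THF–H2O, rt (argon)
Reagents that add atoms: 3-chloroperoxybenzoic acid, O=C(OO)c1cccc(Cl)c1
Why: the peracid adds to each aldehyde to give a Criegee adduct, and the ring B carbon (C6' or C8'), made electron-rich by the free ortho/para hydroxyl groups at C5' and C7', migrates from carbon to oxygen with loss of 3-chlorobenzoate to give the bis-formate, whose formate esters are hydrolysed by dilute acid. The closest known reaction type is the Dakin oxidation of ortho-hydroxybenzaldehydes to catechols in its non-basic peracid (Baeyer–Villiger) form. No ring is closed and no stereocentre is formed; the step makes the C6'–O and C8'–O bonds. The selectivity needed is aryl over hydride migration and oxidation of ring B only: the hydroxyl groups of ring B raise the migratory aptitude of the aryl carbon, while ring A and the two 4-aryl rings carry no formyl group and are deactivated as carbonates. The non-basic medium should leave the epimerisable 3,4-cis lactones untouched, and the pentaoxygenated ring stays masked as the bis-formate until the oxidant has been destroyed, which guards against quinone formation.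

Step 12
Reactants: 18 the tetracarbonate with fully oxygenated ring B
Product: 19 (3R,4S,3'S,4'R)-5,7,5',6',7',8'-hexahydroxy-4,4'-bis(4-hydroxyphenyl)-[3,3'-bichromane]-2,2'-dione (CNP0064734.3)
Conditions: H2 (1 atm), Pd/C, THF–EtOAc, rt; filtration and concentration under argon
Reagents that add atoms: none
Why: hydrogenolysis of the four benzyl carbonates gives toluene and carbonic acid monoesters that lose CO2 to release the phenols under neutral, reducing conditions, which protect both the cis lactones and the oxidation-prone ring B.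

**Compound list**
1 | 5,7-dihydroxycoumarin | O=c1ccc2c(O)cc(O)cc2o1 | starting material
2 | 5,7-bis(benzyloxy)coumarin | O=c1ccc2c(OCc3ccccc3)cc(OCc3ccccc3)cc2o1 | intermediate
3 | 4-(benzyloxy)phenylboronic acid | OB(O)c1ccc(OCc2ccccc2)cc1 | starting material
4 | (4S)-5,7-bis(benzyloxy)-4-[4-(benzyloxy)phenyl]chroman-2-one | O=C1C[C@@H](c2ccc(OCc3ccccc3)cc2)c2c(OCc3ccccc3)cc(OCc3ccccc3)cc2O1 | intermediate
5 | 5,7-bis(methoxymethoxy)coumarin | O=c1ccc2c(OCOC)cc(OCOC)cc2o1 | intermediate
6 | (4R)-4-[4-(benzyloxy)phenyl]-5,7-bis(methoxymethoxy)chroman-2-one | O=C1C[C@H](c2ccc(OCc3ccccc3)cc2)c2c(OCOC)cc(OCOC)cc2O1 | intermediate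
7 | lithium enolate of 4 (ring A half) | [Li+].[O-]C1=C[C@@H](c2ccc(OCc3ccccc3)cc2)c2c(OCc3ccccc3)cc(OCc3ccccc3)cc2O1 | intermediate
8 | lithium enolate of 6 (ring B half) | [Li+].[O-]C1=C[C@H](c2ccc(OCc3ccccc3)cc2)c2c(OCOC)cc(OCOC)cc2O1 | intermediate
9 | (3S,4S,3'R,4'R)-5,7-bis(benzyloxy)-4,4'-bis[4-(benzyloxy)phenyl]-5',7'-bis(methoxymethoxy)-[3,3'-bichromane]-2,2'-dione | O=C1Oc2cc(OCc3ccccc3)cc(OCc3ccccc3)c2[C@H](c2ccc(OCc3ccccc3)cc2)[C@H]1[C@@H]1C(=O)Oc2cc(OCOC)cc(OCOC)c2[C@H]1c1ccc(OCc2ccccc2)cc1 | intermediate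
10 | dilithium dienolate of 9 | [Li+].[Li+].[O-]C1=C(C2=C([O-])Oc3cc(OCOC)cc(OCOC)c3[C@H]2c2ccc(OCc3ccccc3)cc2)[C@@H](c2ccc(OCc3ccccc3)cc2)c2c(OCc3ccccc3)cc(OCc3ccccc3)cc2O1 | intermediate
11 | (3R,4S,3'S,4'R)-5,7-bis(benzyloxy)-4,4'-bis[4-(benzyloxy)phenyl]-5',7'-bis(methoxymethoxy)-[3,3'-bichromane]-2,2'-dione | O=C1Oc2cc(OCc3ccccc3)cc(OCc3ccccc3)c2[C@H](c2ccc(OCc3ccccc3)cc2)[C@@H]1[C@H]1C(=O)Oc2cc(OCOC)cc(OCOC)c2[C@H]1c1ccc(OCc2ccccc2)cc1 | intermediate
12 | (3R,4S,3'S,4'R)-5,7-dihydroxy-4,4'-bis(4-hydroxyphenyl)-5',7'-bis(methoxymethoxy)-[3,3'-bichromane]-2,2'-dione | O=C1Oc2cc(O)cc(O)c2[C@H](c2ccc(O)cc2)[C@@H]1[C@H]1C(=O)Oc2cc(OCOC)cc(OCOC)c2[C@H]1c1ccc(O)cc1 | intermediate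
13 | (3R,4S,3'S,4'R)-5,7-bis(benzyloxycarbonyloxy)-4,4'-bis[4-(benzyloxycarbonyloxy)phenyl]-5',7'-bis(methoxymethoxy)-[3,3'-bichromane]-2,2'-dione | O=C1Oc2cc(OC(=O)OCc3ccccc3)cc(OC(=O)OCc3ccccc3)c2[C@H](c2ccc(OC(=O)OCc3ccccc3)cc2)[C@@H]1[C@H]1C(=O)Oc2cc(OCOC)cc(OCOC)c2[C@H]1c1ccc(OC(=O)OCc2ccccc2)cc1 | intermediate
14 | (3R,4S,3'S,4'R)-5,7-bis(benzyloxycarbonyloxy)-4,4'-bis[4-(benzyloxycarbonyloxy)phenyl]-5',7'-dihydroxy-[3,3'-bichromane]-2,2'-dione | O=C1Oc2cc(OC(=O)OCc3ccccc3)cc(OC(=O)OCc3ccccc3)c2[C@H](c2ccc(OC(=O)OCc3ccccc3)cc2)[C@@H]1[C@H]1C(=O)Oc2cc(O)cc(O)c2[C@H]1c1ccc(OC(=O)OCc2ccccc2)cc1 | intermediate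
15 | 6',8'-bis[chloro(methoxy)methyl] derivative of 14 | O=C1Oc2cc(OC(=O)OCc3ccccc3)cc(OC(=O)OCc3ccccc3)c2[C@H](c2ccc(OC(=O)OCc3ccccc3)cc2)[C@@H]1[C@H]1C(=O)Oc2c(C(Cl)OC)c(O)c(C(Cl)OC)c(O)c2[C@H]1c1ccc(OC(=O)OCc2ccccc2)cc1 | intermediate
16 | (3R,4S,3'S,4'R)-5,7-bis(benzyloxycarbonyloxy)-4,4'-bis[4-(benzyloxycarbonyloxy)phenyl]-5',7'-dihydroxy-2,2'-dioxo-[3,3'-bichromane]-6',8'-dicarbaldehyde | O=C1Oc2cc(OC(=O)OCc3ccccc3)cc(OC(=O)OCc3ccccc3)c2[C@H](c2ccc(OC(=O)OCc3ccccc3)cc2)[C@@H]1[C@H]1C(=O)Oc2c(C=O)c(O)c(C=O)c(O)c2[C@H]1c1ccc(OC(=O)OCc2ccccc2)cc1 | intermediate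
17 | 6',8'-bis(formyloxy)-5',7'-dihydroxy analogue of 16 (bis-formate) | O=C1Oc2cc(OC(=O)OCc3ccccc3)cc(OC(=O)OCc3ccccc3)c2[C@H](c2ccc(OC(=O)OCc3ccccc3)cc2)[C@@H]1[C@H]1C(=O)Oc2c(OC=O)c(O)c(OC=O)c(O)c2[C@H]1c1ccc(OC(=O)OCc2ccccc2)cc1 | intermediate
18 | (3R,4S,3'S,4'R)-5,7-bis(benzyloxycarbonyloxy)-4,4'-bis[4-(benzyloxycarbonyloxy)phenyl]-5',6',7',8'-tetrahydroxy-[3,3'-bichromane]-2,2'-dione | O=C1Oc2cc(OC(=O)OCc3ccccc3)cc(OC(=O)OCc3ccccc3)c2[C@H](c2ccc(OC(=O)OCc3ccccc3)cc2)[C@@H]1[C@H]1C(=O)Oc2c(O)c(O)c(O)c(O)c2[C@H]1c1ccc(OC(=O)OCc2ccccc2)cc1 | intermediate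
19 | (3R,4S,3'S,4'R)-5,7,5',6',7',8'-hexahydroxy-4,4'-bis(4-hydroxyphenyl)-[3,3'-bichromane]-2,2'-dione | O=C1Oc2cc(O)cc(O)c2[C@H](c2ccc(O)cc2)[C@@H]1[C@H]1C(=O)Oc2c(O)c(O)c(O)c(O)c2[C@H]1c1ccc(O)cc1 | target

**Step count and risks**
Total step count: 12. Longest linear sequence: 10 steps (steps 3, 4, 5–12 from 1; the branch through steps 1 and 2 is of equal length).

Steps most likely to fail:

1. Step 5. The two lactone enolates are nearly identical, so homocoupling competes statistically. Bond formation between two carbons that each carry a diarylmethine neighbour may also be slow enough for oxidation of the enolates to the 4-arylcoumarins to take over. Fallback, from 4 and 6 back to 9: the coupling is made intramolecular through a silicon tether. Enolate 7 is quenched with excess i-Pr2SiCl2 to give the chlorosilyl ketene acetal F1, and the excess dichlorosilane is removed under vacuum. Enolate 8 is added to give the unsymmetrical diisopropylsilyl bis(ketene acetal) F2. One-electron oxidation with Cu(OTf)2 (divalent copper) in MeCN–THF at −40 °C, as known for silyl bis-enol ethers of ketones, should then join C3 and C3' within the tether and give 9 after aqueous work-up.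

2. Step 6. Incomplete second deprotonation at the hindered C3/C3' positions, or proton exchange between a mono-enolate and already protonated material, would return the thermodynamically preferred trans lactones. Facial selectivity of the protonation may also be eroded. Fallback, from 9 back to 11: the dienolate 10 is trapped with Me3SiCl to give the neutral bis(trimethylsilyl ketene acetal) F3, which is freed from amine and lithium salts by non-aqueous work-up. It is then protodesilylated with CF3CO2H in CH2Cl2 at −78 °C, so that protonation takes place on a neutral ketene acetal under acidic conditions where no enolate is present to equilibrate the product.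

3. Step 11. At the second aldehyde, hydride migration may compete with aryl migration and give a carboxylic acid. The free-phenol ring may also be over-oxidised to quinones before or after the formates are cleaved. Fallback, from 16 back to 18: the two ring B phenols are silylated (t-BuMe2SiOTf, 2,6-lutidine, CH2Cl2, −78 °C) to give the bis(silyl ether) F4. Its aldehydes are no longer hydrogen-bonded and its ring carries no free hydroxyl group. Baeyer–Villiger oxidation of this 2,6-dioxygenated dialdehyde with mCPBA should give the fully protected bis-formate F5. HF·pyridine in THF followed by dilute HCl under argon then removes the silyl and formyl groups to give 18.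

**Further compounds**
F1 | step 5 | chloro(diisopropyl)silyl ketene acetal of 4 | CC(C)[Si](Cl)(OC1=C[C@@H](c2ccc(OCc3ccccc3)cc2)c2c(OCc3ccccc3)cc(OCc3ccccc3)cc2O1)C(C)C
F2 | step 5 | diisopropylsilyl bis(ketene acetal) of 4 and 6 | CC(C)[Si](OC1=C[C@@H](c2ccc(OCc3ccccc3)cc2)c2c(OCc3ccccc3)cc(OCc3ccccc3)cc2O1)(OC1=C[C@H](c2ccc(OCc3ccccc3)cc2)c2c(OCOC)cc(OCOC)cc2O1)C(C)C
F3 | step 6 | bis(trimethylsilyl ketene acetal) of 9 | C[Si](C)(C)OC1=C(C2=C(O[Si](C)(C)C)Oc3cc(OCOC)cc(OCOC)c3[C@H]2c2ccc(OCc3ccccc3)cc2)[C@@H](c2ccc(OCc3ccccc3)cc2)c2c(OCc3ccccc3)cc(OCc3ccccc3)cc2O1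
F4 | step 11 | 5',7'-bis(tert-butyldimethylsilyl) ether of 16 | O=C1Oc2cc(OC(=O)OCc3ccccc3)cc(OC(=O)OCc3ccccc3)c2[C@H](c2ccc(OC(=O)OCc3ccccc3)cc2)[C@@H]1[C@H]1C(=O)Oc2c(C=O)c(O[Si](C)(C)C(C)(C)C)c(C=O)c(O[Si](C)(C)C(C)(C)C)c2[C@H]1c1ccc(OC(=O)OCc2ccccc2)cc1
F5 | step 11 | 6',8'-bis(formyloxy)-5',7'-bis(tert-butyldimethylsilyloxy) analogue of 18 | O=C1Oc2cc(OC(=O)OCc3ccccc3)cc(OC(=O)OCc3ccccc3)c2[C@H](c2ccc(OC(=O)OCc3ccccc3)cc2)[C@@H]1[C@H]1C(=O)Oc2c(OC=O)c(O[Si](C)(C)C(C)(C)C)c(OC=O)c(O[Si](C)(C)C(C)(C)C)c2[C@H]1c1ccc(OC(=O)OCc2ccccc2)cc1
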